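## Retrosynthetic overview

1. Ester C–O: the target comes from macrophorin A and prochiral 3-hydroxy-3-methylglutaric anhydride. A catalyst-controlled desymmetrising ring opening sets the glutarate centre.
2. Carbinol C–H: macrophorin A comes from 4'-oxomacrophorin A by hydroxyl-directed hydride delivery on the oxirane face.
3. Rings A and B in one operation: 4'-oxomacrophorin A comes from the linear farnesyl epoxyquinone. The step is a proton-initiated chair–chair bicyclisation on the finished, unprotected head group, ended by loss of a C12 proton.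
4. Oxirane: the epoxyquinone comes from a quinone monoketal by asymmetric nucleophilic epoxidation, and the monoketal comes from a farnesylphenol by oxidative dearomatisation.
5. Aryl–C1 bond: the farnesylphenol comes from 3-hydroxybenzyl alcohol and farnesol. Ring order: the head ring is bought as the arene, the oxirane is formed first, then ring A and ring B together.

Assumption: the target is as drawn, with a (3R)-glutarate; the sense of induction of the tartrate, the IDPi acid and the cinchona diether is not asserted, and each is available in two mirror-image or pseudo-enantiomeric forms.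

## Route

Step 1
Reactants: 1 (2E,6E)-farnesol
Product: 2 (2E,6E)-farnesyl bromide
Conditions: PBr3 (0.4 equiv), Et2O, 0 °C
Reagents that add atoms: phosphorus tribromide, BrP(Br)Br
Why: PBr3 bromination of a primary allylic alcohol goes through the phosphite ester by SN2 displacement at 0 °C, so there is no allylic transposition, both E alkenes are kept and no stereocentre is formed.

Step 2
Reactants: 2 (2E,6E)-farnesyl bromide; 3 3-hydroxybenzyl alcohol
Product: 5 2-[(2E,6E)-farnesyl]-5-(hydroxymethyl)phenol, via sodium 3-(hydroxymethyl)phenoxide 4 (not isolated)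
Conditions: NaH (1.0 equiv per 3), toluene, 0 °C to rt; 3 in 1.5-fold excess
Reagents that add atoms: none
Why: Ortho-selective C-allylation of a phenoxide (tight sodium ion pair in a non-polar medium, the laboratory counterpart of aromatic prenyl transfer) attacks C1 of 2 by SN2 from the less hindered ortho carbon, para to CH2OH, so the E geometry is kept, the less acidic benzylic OH stays untouched and no stereocentre is formed.

Step 3
Reactants: 5 2-[(2E,6E)-farnesyl]-5-(hydroxymethyl)phenol
Product: 7 2-[(2E,6E)-farnesyl]-5-(hydroxymethyl)-4,4-dimethoxycyclohexa-2,5-dien-1-one, via 2-farnesyl-5-(hydroxymethyl)-4-methoxyphenol 6 (not isolated)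
Conditions: PhI(OAc)2 (2.2 equiv), MeOH, 0 °C to rt
Reagents that add atoms: methanol, CO
Why: Twofold oxidative dearomatisation with trivalent iodine (phenol to para-quinone monoketal oxidation) traps methanol twice at the free para carbon; the phenol is oxidised far faster than the isolated trisubstituted alkenes, and no stereocentre is formed.

Step 4
Reactants: 7 2-[(2E,6E)-farnesyl]-5-(hydroxymethyl)-4,4-dimethoxycyclohexa-2,5-dien-1-one
Product: 8 (1S,6R)-1-[(2E,6E)-farnesyl]-4-(hydroxymethyl)-5,5-dimethoxy-7-oxabicyclo[4.1.0]hept-3-en-2-one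
Conditions: Ph3COOH (1.5 equiv), NaN(SiMe3)2 (2.2 equiv), diisopropyl tartrate (1.2 equiv; the enantiomer that delivers the (1S,6R)-oxirane), 4 Å MS, toluene, −65 °C
Reagents that add atoms: trityl hydroperoxide, OOC(c1ccccc1)(c1ccccc1)c1ccccc1
Why: In this hydroxyl-directed, tartrate-mediated nucleophilic (Weitz–Scheffer type) epoxidation the sodium alkoxide of the CH2OH group, the tartrate and the trityl peroxide form a chiral aggregate that delivers the peroxide to the only unsubstituted enone β-carbon, so the ketal fixes the regiochemistry, the tartrate sets both oxirane centres (1S,6R) at once, and the isolated alkenes are inert to a nucleophilic peroxide.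

Step 5
Reactants: 8 (1S,6R)-1-[(2E,6E)-farnesyl]-4-(hydroxymethyl)-5,5-dimethoxy-7-oxabicyclo[4.1.0]hept-3-en-2-one
Product: 9 (1S,6R)-1-[(2E,6E)-farnesyl]-4-(hydroxymethyl)-7-oxabicyclo[4.1.0]hept-3-ene-2,5-dione
Conditions: 48% aq. HF, MeCN, 0 °C
Reagents that add atoms: water, O
Why: Acid-catalysed ketal hydrolysis frees the second carbonyl; the electron-poor oxirane does not ionise, dilute HF does not protonate trisubstituted alkenes, and both oxirane centres are untouched.

Step 6
Reactants: 9 (1S,6R)-1-[(2E,6E)-farnesyl]-4-(hydroxymethyl)-7-oxabicyclo[4.1.0]hept-3-ene-2,5-dione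
Product: 10 4'-oxomacrophorin A, (1S,6R)-4-(hydroxymethyl)-1-{[(1S,4aS,8aS)-5,5,8a-trimethyl-2-methylidenedecahydronaphthalen-1-yl]methyl}-7-oxabicyclo[4.1.0]hept-3-ene-2,5-dione
Conditions: confined chiral IDPi Brønsted acid (BINOL-derived imidodiphosphorimidate with N-SO2CF3 groups, the enantiomer that leads to the 5S,10S,9S series; 5 mol %), (CF3)3COH, 0.02 M, 0 °C, then Et3N
Reagents that add atoms: none
Why: Proposed new method: a strong confined chiral acid in a non-nucleophilic fluorinated alcohol protonates only the slim terminal isopropylidene (the 2,3-alkene is inductively deactivated by the epoxydione, and the oxirane between two carbonyl groups cannot ionise), the E,E-triene closes through the chair–chair fold (Stork–Eschenmoser) inside the chiral pocket so that C5, C10 and C9 are set together as 5S,10S,9S under catalyst control with the side chain equatorial, and the buried hindered counter-anion reaches only the exposed C12 methyl protons of the C8 cation, giving the exocyclic alkene, which is too bulky to re-enter the pocket and isomerise; the closest known reaction types are the IDPi-catalysed proton-initiated cyclisation of homofarnesol to ambrox and the exo-selective proton abstraction from tertiary cations by hindered bases, and the step copies the late-stage cyclase reaction of the biosynthesis.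

Step 7
Reactants: 10 4'-oxomacrophorin A
Product: 11 macrophorin A, (1S,5R,6S)-5-hydroxy-4-(hydroxymethyl)-1-{[(1S,4aS,8aS)-5,5,8a-trimethyl-2-methylidenedecahydronaphthalen-1-yl]methyl}-7-oxabicyclo[4.1.0]hept-3-en-2-one
Conditions: iBu2AlH (3.0 equiv), THF, −78 °C; aq. potassium sodium tartrate
Reagents that add atoms: none
Why: In this hydroxyl-directed, chelation-controlled 1,2-reduction the aluminium alkoxide of the CH2OH group activates the neighbouring carbonyl (the other one is shielded by the quaternary oxirane carbon), and a second iBu2AlH held on the oxirane oxygen, with the drimanylmethyl group blocking the opposite face, delivers hydride on the oxirane face, so the new carbinol is 5R with OH anti to the epoxide.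

Step 8
Reactants: 11 macrophorin A; 12 3-hydroxy-3-methylglutaric anhydride
Product: 13 target, with a (3R)-3-hydroxy-3-methylglutarate half ester
Conditions: 12 (2 equiv), (DHQD)2AQN or (DHQ)2AQN [hydroquinidine or hydroquinine anthraquinone-1,4-diyl diether] (30 mol %; the one required for the (3R)-glutarate), Et2O–toluene, −20 °C; aq. citric acid wash; HPLC
Reagents that add atoms: none
Why: Proposed new method: cinchona-alkaloid general-base catalysis of the alcoholysis of a prochiral cyclic anhydride (known for methanol, benzyl and allyl alcohols on 3-substituted glutaric anhydrides) is extended to a complex primary allylic alcohol as the limiting nucleophile, so the quinuclidine activates the unhindered primary OH and leaves the secondary one, the catalyst picks one of the two enantiotopic carbonyl groups and sets the glutarate centre as 3R, no protecting group is needed, and any 3S epimer is a diastereomer that HPLC removes.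

## Compound list

1 | (2E,6E)-farnesol | CC(C)=CCC/C(C)=C/CC/C(C)=C/CO | starting material
2 | (2E,6E)-farnesyl bromide | CC(C)=CCC/C(C)=C/CC/C(C)=C/CBr | intermediate
3 | 3-hydroxybenzyl alcohol | OCc1cccc(O)c1 | starting material
4 | sodium 3-(hydroxymethyl)phenoxide | [Na+].[O-]c1cccc(CO)c1 | intermediate
5 | 2-[(2E,6E)-farnesyl]-5-(hydroxymethyl)phenol | CC(C)=CCC/C(C)=C/CC/C(C)=C/Cc1ccc(CO)cc1O | intermediate
6 | 2-[(2E,6E)-farnesyl]-5-(hydroxymethyl)-4-methoxyphenol | CC(C)=CCC/C(C)=C/CC/C(C)=C/Cc1cc(OC)c(CO)cc1O | intermediate
7 | 2-[(2E,6E)-farnesyl]-5-(hydroxymethyl)-4,4-dimethoxycyclohexa-2,5-dien-1-one | CC(C)=CCC/C(C)=C/CC/C(C)=C/CC1=CC(OC)(OC)C(CO)=CC1=O | intermediate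
8 | (1S,6R)-1-[(2E,6E)-farnesyl]-4-(hydroxymethyl)-5,5-dimethoxy-7-oxabicyclo[4.1.0]hept-3-en-2-one | CC(C)=CCC/C(C)=C/CC/C(C)=C/C[C@]12O[C@H]1C(OC)(OC)C(CO)=CC2=O | intermediate
9 | (1S,6R)-1-[(2E,6E)-farnesyl]-4-(hydroxymethyl)-7-oxabicyclo[4.1.0]hept-3-ene-2,5-dione | CC(C)=CCC/C(C)=C/CC/C(C)=C/C[C@]12O[C@H]1C(=O)C(CO)=CC2=O | intermediate
10 | 4'-oxomacrophorin A | C=C1CC[C@H]2C(C)(C)CCC[C@]2(C)[C@H]1C[C@]12O[C@H]1C(=O)C(CO)=CC2=O | intermediate
11 | macrophorin A | C=C1CC[C@H]2C(C)(C)CCC[C@]2(C)[C@H]1C[C@]12O[C@H]1[C@H](O)C(CO)=CC2=O | intermediate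
12 | 3-hydroxy-3-methylglutaric anhydride | CC1(O)CC(=O)OC(=O)C1 | starting material
13 | target, (3R)-glutarate | C=C1CC[C@H]2C(C)(C)CCC[C@]2(C)[C@H]1C[C@]12O[C@H]1[C@H](O)C(COC(=O)C[C@](C)(O)CC(=O)O)=CC2=O | target

## Step count and risks

Total step count: 8. Longest linear sequence: 8 steps (1 to 13).

**Step 6 (highest risk).**
- The C8 cation may lose H7 or H9 to give endocyclic alkenes.
- The closure may stop after ring A.
- The acid may re-protonate the exocyclic alkene.
- Fallback, from 9 back to 11: reduction and cyclisation change places, and the ring closure is handed to the enzyme that performs it in nature. Compound 9 is reduced with iBu2AlH (THF, −78 °C, same directing effects as in step 7) to the linear epoxyquinol (1S,5R,6S)-1-[(2E,6E)-farnesyl]-5-hydroxy-4-(hydroxymethyl)-7-oxabicyclo[4.1.0]hept-3-en-2-one F1. F1 is then fed to resting cells or microsomes of yeast or Aspergillus oryzae expressing the membrane-bound macrophorin cyclase MacJ. The enzyme protonates the terminal alkene and releases the drimane with the exocyclic alkene, which is 11.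

**Step 8.**
- OH and CH3 on the anhydride are of similar size, so the catalyst may distinguish the two carbonyl groups poorly.
- Fallback, from 11 back to 13: the glutarate centre is made beforehand by enzymatic desymmetrisation. Commercial dimethyl 3-hydroxy-3-methylglutarate is hydrolysed with pig liver esterase (pH 7 buffer) to (3S)-3-hydroxy-5-methoxy-3-methyl-5-oxopentanoic acid F2. The free acid of F2 is coupled to the primary OH of 11 (EDC·HCl, cat. DMAP, CH2Cl2, 0 °C) to give the target's methyl ester F3. The unhindered methyl ester is then cleaved with Me3SnOH (1,2-dichloroethane, 60 °C; dilute acid work-up) to give 13. Esterifying the acid arm of the (S) half ester gives the (3R) descriptor of the target.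

**Step 7.**
- Hydride may enter anti to the oxirane and give the syn epimer.
- Fallback, from 10 back to 11: the syn epimer is made on purpose and then inverted. NaBH4/CeCl3·7H2O (MeOH, −78 °C) gives 4'-epi-macrophorin A F4. TBSCl/imidazole (CH2Cl2, 0 °C) caps the primary OH to give 4'-epi-macrophorin A primary TBS ether F5. Mitsunobu inversion (4-nitrobenzoic acid, PPh3, DIAD, THF, 0 °C) gives the inverted 4'-(4-nitrobenzoate) TBS ether F6. K2CO3/MeOH (0 °C) gives macrophorin A primary TBS ether F7, and 3HF·NEt3 (MeCN) frees 11.

## Further compounds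

F1 | step 6 | (1S,5R,6S)-1-[(2E,6E)-farnesyl]-5-hydroxy-4-(hydroxymethyl)-7-oxabicyclo[4.1.0]hept-3-en-2-one | CC(C)=CCC/C(C)=C/CC/C(C)=C/C[C@]12O[C@H]1[C@H](O)C(CO)=CC2=O
F2 | step 8 | (3S)-3-hydroxy-5-methoxy-3-methyl-5-oxopentanoic acid | OC(=O)C[C@](C)(O)CC(=O)OC
F3 | step 8 | methyl ester of the target | C=C1CC[C@H]2C(C)(C)CCC[C@]2(C)[C@H]1C[C@]12O[C@H]1[C@H](O)C(COC(=O)C[C@](C)(O)CC(=O)OC)=CC2=O
F4 | step 7 | 4'-epi-macrophorin A | C=C1CC[C@H]2C(C)(C)CCC[C@]2(C)[C@H]1C[C@]12O[C@H]1[C@@H](O)C(CO)=CC2=O
F5 | step 7 | 4'-epi-macrophorin A primary TBS ether | C=C1CC[C@H]2C(C)(C)CCC[C@]2(C)[C@H]1C[C@]12O[C@H]1[C@@H](O)C(CO[Si](C)(C)C(C)(C)C)=CC2=O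
F6 | step 7 | inverted 4'-(4-nitrobenzoate) TBS ether | C=C1CC[C@H]2C(C)(C)CCC[C@]2(C)[C@H]1C[C@]12O[C@H]1[C@H](OC(=O)c1ccc([N+](=O)[O-])cc1)C(CO[Si](C)(C)C(C)(C)C)=CC2=O
F7 | step 7 | macrophorin A primary TBS ether | C=C1CC[C@H]2C(C)(C)CCC[C@]2(C)[C@H]1C[C@]12O[C@H]1[C@H](O)C(CO[Si](C)(C)C(C)(C)C)=CC2=O
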